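**Assumption:** the SMILES has no stereocentre and the diaryl ether axes rotate freely, so the target is achiral and no stereocontrol is needed.

## Retrosynthetic overview

1. The target has no C–C bond outside its five benzene rings, so the four aryl–O bonds are the strategic bonds; the last step is global O-demethylation of the trideca-O-methyl ether 18.
2. C–O–D bond: Ullmann coupling of ABC bromide 12 with DE phenol 17.
3. Key B–O–C bond: ring C reacts with reversed polarity. Its electron-rich aryl carbon becomes an aryl-cation equivalent in the aryl(trimethoxyphenyl)iodonium salt 6 and is captured, metal-free, by the doubly ortho-substituted phenol 11; the ring C bromide survives.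
4. AB phenol 11 and DE phenol 17 each come from an ortho-bromobenzaldehyde plus a phenol (Ullmann), then Baeyer–Villiger/Dakin conversion of CHO into OH.
5. No ring is built: all five rings are bought as oxygenated benzenes and joined in the order A+B, D+E, AB+C, ABC+DE.

## Route

Step 1
Reactants: 1 2-bromo-6-methoxyphenol
Product: 2 2-bromo-4-iodo-6-methoxyphenol
Conditions: NIS (1.05 equiv), TsOH·H2O (10 mol%), MeCN, 0 °C to rt
Reagents that add atoms: N-iodosuccinimide, O=C1CCC(=O)N1I
Why: Electrophilic aromatic iodination in which the free OH directs para, and since both ortho positions are blocked by Br and OMe only C4 is attacked.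

Step 2
Reactants: 2 2-bromo-4-iodo-6-methoxyphenol
Product: 3 1-bromo-5-iodo-2,3-dimethoxybenzene
Conditions: MeI (1.5 equiv), K2CO3 (2 equiv), DMF, rt
Reagents that add atoms: iodomethane, CI
Why: Williamson O-methylation of the phenoxide, which masks the phenol that would otherwise be oxidised in step 3 and sets up the same methyl protection as all other rings.

Step 3
Reactants: 3 1-bromo-5-iodo-2,3-dimethoxybenzene; 4 1,3,5-trimethoxybenzene
Product: 6 (3-bromo-4,5-dimethoxyphenyl)(2,4,6-trimethoxyphenyl)iodonium tosylate, via hydroxy(tosyloxy)iodoarene 5 (not isolated)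
Conditions: mCPBA (1.1 equiv), TsOH·H2O (1.05 equiv), MeCN, 77 °C, 30 min; then 4 (1.0 equiv), 77 °C, 5 min; Et2O trituration
Reagents that add atoms: p-toluenesulfonic acid, Cc1ccc(cc1)S(=O)(=O)O
Why: One-pot diaryliodonium synthesis in which mCPBA/TsOH oxidise the aryl iodide to the Koser-type trivalent-iodine species 5, which the very nucleophilic 1,3,5-trimethoxybenzene attacks by electrophilic aromatic substitution, turning C1 of ring C into an aryl-cation equivalent (the oxygen from mCPBA leaves as water).

Step 4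
Reactants: 7 2-bromo-4,6-dimethoxybenzaldehyde; 8 2,4,6-trimethoxyphenol
Product: 9 2,4-dimethoxy-6-(2,4,6-trimethoxyphenoxy)benzaldehyde (AB aldehyde)
Conditions: CuI (10 mol%), picolinic acid (20 mol%), K3PO4 (2 equiv), DMSO, 90 °C, Ar
Reagents that add atoms: none
Why: Ullmann-type copper-catalysed diaryl ether synthesis in which the ortho-formyl group activates the C–Br bond and the picolinic acid ligand tolerates the doubly ortho-substituted phenol.

Step 5
Reactants: 9 2,4-dimethoxy-6-(2,4,6-trimethoxyphenoxy)benzaldehyde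
Product: 11 2,4-dimethoxy-6-(2,4,6-trimethoxyphenoxy)phenol (AB phenol), via aryl formate 10 (not isolated)
Conditions: mCPBA (1.2 equiv), CH2Cl2, 0 °C to rt; aq NaHCO3 wash; then K2CO3 (0.1 equiv), MeOH, rt
Reagents that add atoms: 3-chloroperoxybenzoic acid, OOC(=O)c1cccc(Cl)c1
Why: Baeyer–Villiger (Dakin-type) oxidation in which the electron-rich ortho,para-trioxygenated aryl group migrates in preference to H, and the resulting formate is cleaved by base-catalysed methanolysis.

Step 6
Reactants: 11 2,4-dimethoxy-6-(2,4,6-trimethoxyphenoxy)phenol; 6 (3-bromo-4,5-dimethoxyphenyl)(2,4,6-trimethoxyphenyl)iodonium tosylate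
Product: 12 1-bromo-5-[2,4-dimethoxy-6-(2,4,6-trimethoxyphenoxy)phenoxy]-2,3-dimethoxybenzene (ABC bromide)
Conditions: 6 (1.2 equiv), Cs2CO3 (1.5 equiv), MeCN, 55 °C, Ar
Reagents that add atoms: none
Why: Metal-free O-arylation of a phenoxide with a diaryliodonium salt (ligand exchange at trivalent iodine, then ligand coupling), in which the normally nucleophilic ring C carbon reacts as an aryl cation, the electron-rich doubly ortho-substituted trimethoxyphenyl group stays on iodine as a dummy ligand, the blocked ortho and para positions of 11 leave only O-arylation open, and the C–Br bond is untouched.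

Step 7
Reactants: 13 2-bromo-3,4,5-trimethoxybenzaldehyde; 14 3,4,5-trimethoxyphenol
Product: 15 3,4,5-trimethoxy-2-(3,4,5-trimethoxyphenoxy)benzaldehyde (DE aldehyde)
Conditions: CuI (10 mol%), picolinic acid (20 mol%), K3PO4 (2 equiv), DMSO, 90 °C, Ar
Reagents that add atoms: none
Why: Ullmann-type copper-catalysed diaryl ether synthesis on an ortho-carbonyl-activated bromide with an unhindered phenol, the same kind of coupling classically used for 2-bromo-3,4,5-trimethoxybenzoyl electrophiles.

Step 8
Reactants: 15 3,4,5-trimethoxy-2-(3,4,5-trimethoxyphenoxy)benzaldehyde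
Product: 17 3,4,5-trimethoxy-2-(3,4,5-trimethoxyphenoxy)phenol (DE phenol), via aryl formate 16 (not isolated)
Conditions: mCPBA (1.2 equiv), CH2Cl2, 0 °C to rt; aq NaHCO3 wash; then K2CO3 (0.1 equiv), MeOH, rt
Reagents that add atoms: 3-chloroperoxybenzoic acid, OOC(=O)c1cccc(Cl)c1
Why: Baeyer–Villiger (Dakin-type) oxidation with migration of the electron-rich aryl group bearing ortho-aryloxy and para-methoxy donors, followed by methanolysis of the formate.

Step 9
Reactants: 12 1-bromo-5-[2,4-dimethoxy-6-(2,4,6-trimethoxyphenoxy)phenoxy]-2,3-dimethoxybenzene; 17 3,4,5-trimethoxy-2-(3,4,5-trimethoxyphenoxy)phenol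
Product: 18 5-[2,4-dimethoxy-6-(2,4,6-trimethoxyphenoxy)phenoxy]-1,2-dimethoxy-3-[3,4,5-trimethoxy-2-(3,4,5-trimethoxyphenoxy)phenoxy]benzene (trideca-O-methyl ether of the target)
Conditions: CuI (20 mol%), picolinic acid (40 mol%), K3PO4 (2 equiv), DMSO, 110 °C, Ar
Reagents that add atoms: none
Why: Ullmann-type copper-catalysed diaryl ether synthesis with a ligand system that accepts ortho-substituted bromides and phenols, and with only one C–Br bond and one free OH present there is no chemoselectivity issue.

Step 10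
Reactants: 18 trideca-O-methyl ether of the target
Product: 20 pseudopentafuhalol D, via per-O-dibromoboryl ether 19 (not isolated)
Conditions: BBr3 (26 equiv), CH2Cl2, −78 °C to rt, Ar; then degassed H2O, 0 °C; Sephadex LH-20 (MeOH)
Reagents that add atoms: none
Why: Lewis-acid aryl methyl ether cleavage (BBr3 demethylation) in which bromide attacks only the methyl carbons, so the four diaryl ether bonds are inert and the aryl borates hydrolyse on quenching.

## Compound list

1 | 2-bromo-6-methoxyphenol | COc1cccc(Br)c1O | starting material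
2 | 2-bromo-4-iodo-6-methoxyphenol | COc1cc(I)cc(Br)c1O | intermediate
3 | 1-bromo-5-iodo-2,3-dimethoxybenzene | COc1cc(I)cc(Br)c1OC | intermediate
4 | 1,3,5-trimethoxybenzene | COc1cc(OC)cc(OC)c1 | starting material
5 | 1-bromo-5-[hydroxy(tosyloxy)iodanyl]-2,3-dimethoxybenzene (Koser-type species, not isolated) | COc1cc(I(O)OS(=O)(=O)c2ccc(C)cc2)cc(Br)c1OC | intermediate
6 | (3-bromo-4,5-dimethoxyphenyl)(2,4,6-trimethoxyphenyl)iodonium tosylate | COc1cc([I+]c2c(OC)cc(OC)cc2OC)cc(Br)c1OC.Cc1ccc(cc1)S(=O)(=O)[O-] | intermediate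
7 | 2-bromo-4,6-dimethoxybenzaldehyde | COc1cc(Br)c(C=O)c(OC)c1 | starting material
8 | 2,4,6-trimethoxyphenol | COc1cc(OC)c(O)c(OC)c1 | starting material
9 | 2,4-dimethoxy-6-(2,4,6-trimethoxyphenoxy)benzaldehyde (AB aldehyde) | COc1cc(OC)c(C=O)c(Oc2c(OC)cc(OC)cc2OC)c1 | intermediate
10 | 2,4-dimethoxy-6-(2,4,6-trimethoxyphenoxy)phenyl formate (not isolated) | COc1cc(OC)c(OC=O)c(Oc2c(OC)cc(OC)cc2OC)c1 | intermediate
11 | 2,4-dimethoxy-6-(2,4,6-trimethoxyphenoxy)phenol (AB phenol) | COc1cc(OC)c(O)c(Oc2c(OC)cc(OC)cc2OC)c1 | intermediate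
12 | 1-bromo-5-[2,4-dimethoxy-6-(2,4,6-trimethoxyphenoxy)phenoxy]-2,3-dimethoxybenzene (ABC bromide) | COc1cc(OC)c(Oc2cc(OC)c(OC)c(Br)c2)c(Oc2c(OC)cc(OC)cc2OC)c1 | intermediate
13 | 2-bromo-3,4,5-trimethoxybenzaldehyde | COc1cc(C=O)c(Br)c(OC)c1OC | starting material
14 | 3,4,5-trimethoxyphenol | COc1cc(O)cc(OC)c1OC | starting material
15 | 3,4,5-trimethoxy-2-(3,4,5-trimethoxyphenoxy)benzaldehyde (DE aldehyde) | COc1cc(C=O)c(Oc2cc(OC)c(OC)c(OC)c2)c(OC)c1OC | intermediate
16 | 3,4,5-trimethoxy-2-(3,4,5-trimethoxyphenoxy)phenyl formate (not isolated) | COc1cc(OC=O)c(Oc2cc(OC)c(OC)c(OC)c2)c(OC)c1OC | intermediate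
17 | 3,4,5-trimethoxy-2-(3,4,5-trimethoxyphenoxy)phenol (DE phenol) | COc1cc(O)c(Oc2cc(OC)c(OC)c(OC)c2)c(OC)c1OC | intermediate
18 | 5-[2,4-dimethoxy-6-(2,4,6-trimethoxyphenoxy)phenoxy]-1,2-dimethoxy-3-[3,4,5-trimethoxy-2-(3,4,5-trimethoxyphenoxy)phenoxy]benzene (trideca-O-methyl ether of the target) | COc1cc(OC)c(Oc2cc(OC)cc(OC)c2Oc2cc(OC)c(OC)c(Oc3cc(OC)c(OC)c(OC)c3Oc3cc(OC)c(OC)c(OC)c3)c2)c(OC)c1 | intermediate
19 | idealised tridecakis(O-dibromoboryl) derivative of the target (not isolated) | BrB(Br)Oc1cc(OB(Br)Br)c(Oc2cc(OB(Br)Br)cc(OB(Br)Br)c2Oc2cc(OB(Br)Br)c(OB(Br)Br)c(Oc3cc(OB(Br)Br)c(OB(Br)Br)c(OB(Br)Br)c3Oc3cc(OB(Br)Br)c(OB(Br)Br)c(OB(Br)Br)c3)c2)c(OB(Br)Br)c1 | intermediate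
20 | pseudopentafuhalol D, 5-[2,4-dihydroxy-6-(2,4,6-trihydroxyphenoxy)phenoxy]-3-[3,4,5-trihydroxy-2-(3,4,5-trihydroxyphenoxy)phenoxy]benzene-1,2-diol (achiral) | Oc1cc(O)c(Oc2cc(O)cc(O)c2Oc2cc(O)c(O)c(Oc3cc(O)c(O)c(O)c3Oc3cc(O)c(O)c(O)c3)c2)c(O)c1 | target

## Step count and risks

Total steps: 10. Longest linear sequence: 6 (steps 1, 2, 3, 6, 9, 10); the AB branch (steps 4, 5) and the DE branch (steps 7, 8) are run in parallel.

**Step 6 (iodonium O-arylation of the hindered, very electron-rich phenol 11).** The phenoxide might be oxidised by single-electron transfer to the iodonium salt, or ligand coupling might be slow. The fallback sets out from phenol 11 and iodide 3 and comes back at bromide 12. It drops the hypervalent-iodine electrophile and makes the same bond by copper catalysis: 11 and 3 (1.5 equiv) with CuI (10 mol%), picolinic acid (20 mol%) and K3PO4 in DMSO at 80 °C, relying on the faster reaction of C–I over C–Br. It also bypasses step 3 and makes no new compound (none F0).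

**Step 9 (late Ullmann coupling of two large, ortho-substituted, electron-rich partners).** Conversion may stall, or hydrodebromination of 12 may compete. The fallback sets out from bromide 12 and comes back at 18 by inverting the role of ring C from electrophile to boron nucleophile. Bromine–lithium exchange (n-BuLi, THF, −78 °C), then B(OiPr)3 and mild acid work-up, gives {5-[2,4-dimethoxy-6-(2,4,6-trimethoxyphenoxy)phenoxy]-2,3-dimethoxyphenyl}boronic acid F1. F1 is then joined to phenol 17 by Chan–Lam–Evans oxidative coupling (Cu(OAc)2 1 equiv, pyridine, 4 Å molecular sieves, CH2Cl2, air, rt), conditions that work at room temperature and tolerate ortho-substituted phenols.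

**Step 10 (cleavage of thirteen methyl ethers and isolation of an air-sensitive polyphenol).** Demethylation may be incomplete, and the pyrogallol-type rings may oxidise during work-up. The fallback sets out from 18 and comes back at 20 through a stable, chromatographable derivative. After the BBr3 treatment and quench, the crude polyphenol is not purified but acetylated at once (Ac2O, pyridine, DMAP cat., rt) to pseudopentafuhalol D tridecaacetate F2. F2 is purified on silica, which also removes partly demethylated material for recycling. Acid-catalysed methanolysis (AcCl cat. in degassed MeOH, rt to 40 °C, Ar) then releases 20 without exposing phenolates to base.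

## Further compounds

F0 | step 6 | none | none
F1 | step 9 | {5-[2,4-dimethoxy-6-(2,4,6-trimethoxyphenoxy)phenoxy]-2,3-dimethoxyphenyl}boronic acid | COc1cc(OC)c(Oc2cc(OC)c(OC)c(B(O)O)c2)c(Oc2c(OC)cc(OC)cc2OC)c1
F2 | step 10 | pseudopentafuhalol D tridecaacetate | CC(=O)Oc1cc(OC(C)=O)c(Oc2cc(OC(C)=O)cc(OC(C)=O)c2Oc2cc(OC(C)=O)c(OC(C)=O)c(Oc3cc(OC(C)=O)c(OC(C)=O)c(OC(C)=O)c3Oc3cc(OC(C)=O)c(OC(C)=O)c(OC(C)=O)c3)c2)c(OC(C)=O)c1
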